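**Retrosynthetic overview**
- Feature: C1 and C7 of the heptan-3-one chain each carry the same 4-hydroxy-3-methoxyphenyl ring, and the C3 oxygen sits two carbons from C1. It therefore maps onto the allylic carbinol of a hepta-1,6-dien-3-ol whose vinyl ends are C1=C2 and C6=C7.
- Last disconnection: the saturated bis-phenol comes from the O,O'-dibenzyl hept-6-en-3-one by one hydrogenation that also removes both benzyl groups.
- Key disconnection: the aryl–C1 and aryl–C7 bonds are cut together, back to two molecules of 1-(benzyloxy)-4-iodo-2-methoxybenzene and racemic hepta-1,6-dien-3-ol. The C3 ketone arises from the C3 carbinol by palladium hydride transfer.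
- Precursors: the dienol is cut at C3–C4 to acrolein and but-3-enylmagnesium bromide; the iodoarene comes from 4-iodo-2-methoxyphenol by O-benzylation.
- Ring formation: none. Both benzene rings are brought in intact and the chain stays acyclic.

Key step: step 3

Assumption: the target has no stereocentre and no stereogenic alkene, so it is one achiral compound and no enantiocontrol is needed.

**Step 1**
Reactants: 1 acrolein; 2 but-3-enylmagnesium bromide
Product: 4 hepta-1,6-dien-3-ol (racemic), via bromomagnesium hepta-1,6-dien-3-olate 3 (not isolated)
Conditions: THF, −78 → 0 °C; then sat. aq. NH4Cl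
Reagents that add atoms: none
Why: Grignard 1,2-addition to the aldehyde carbonyl of acrolein (no copper, low temperature) forms the C3–C4 bond; the C3 carbinol centre is deliberately racemic because step 3 converts it to the ketone.

**Step 2**
Reactants: 5 4-iodo-2-methoxyphenol
Product: 6 1-(benzyloxy)-4-iodo-2-methoxybenzene
Conditions: BnBr, K2CO3, DMF, rt
Reagents that add atoms: benzyl bromide, BrCc1ccccc1
Why: Williamson ether synthesis, O-alkylation of the phenol by a benzylic bromide under carbonate base, which leaves the aryl iodide untouched.

**Step 3**
Reactants: 4 hepta-1,6-dien-3-ol (racemic); 6 1-(benzyloxy)-4-iodo-2-methoxybenzene (2.3 equiv)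
Product: 8 (E)-1,7-bis[4-(benzyloxy)-3-methoxyphenyl]hept-6-en-3-one, via 1-[4-(benzyloxy)-3-methoxyphenyl]hept-6-en-3-one 7 (not isolated)
Conditions: Pd(OAc)2 (10 mol%), n-Bu4NCl, NaHCO3, degassed DMF, 45 °C then 85 °C
Reagents that add atoms: none
Why: Oxidative addition of 6 to phosphine-free Pd(0) gives an aryl–palladium halide that inserts each terminal alkene of 4 with the aryl group going to the CH2 terminus (C1 and C7), as in a Mizoroki–Heck reaction under Jeffery conditions. At the C1=C2 end the C2–palladium species eliminates the carbinol hydrogen of C3 and the enol tautomerises to the C3 ketone, which is the known Heck arylation of secondary allylic alcohols to β-aryl ketones and the closest precedent; this end should react first at 45 °C and give 7. At 85 °C the isolated C6=C7 alkene of 7 should undergo an ordinary Heck arylation of a 1-alkene, with syn β-hydride elimination giving mainly the E-styrene 8 together with allylarene and other chain-walked alkene isomers of the same oxidation level, which are carried on unseparated. No ring is closed and no stereocentre is created: the racemic C3 centre of 4 is erased and the alkene geometry disappears in step 4. The selectivity needed is terminal-carbon arylation at both alkenes and elimination towards oxygen across C2–C3; the halide-rich neutral pathway with an aryl iodide puts the aryl group on the less hindered carbon, and the oxygen-activated C3–H favours carbonyl formation over the cinnamyl-type alcohol.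

**Step 4**
Reactants: 8 (E)-1,7-bis[4-(benzyloxy)-3-methoxyphenyl]hept-6-en-3-one (with its alkene isomers)
Product: 10 1,7-bis(4-hydroxy-3-methoxyphenyl)heptan-3-one, via 1,7-bis[4-(benzyloxy)-3-methoxyphenyl]heptan-3-one 9 (not isolated)
Conditions: H2 (1 atm), 10% Pd/C, EtOAc–EtOH, rt
Reagents that add atoms: none
Why: Heterogeneous catalytic hydrogenation should saturate the chain alkene in all its positional isomers and hydrogenolyse both aryl benzyl ethers, while the isolated dialkyl ketone and the aryl methyl ethers are inert under these mild conditions.

**Compound list**
1 | acrolein (prop-2-enal) | C=CC=O | starting material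
2 | but-3-enylmagnesium bromide | C=CCC[Mg]Br | starting material
3 | bromomagnesium hepta-1,6-dien-3-olate (racemic) | C=CCCC(O[Mg]Br)C=C | intermediate
4 | hepta-1,6-dien-3-ol (racemic) | C=CCCC(O)C=C | intermediate
5 | 4-iodo-2-methoxyphenol | COc1cc(I)ccc1O | starting material
6 | 1-(benzyloxy)-4-iodo-2-methoxybenzene | COc1cc(I)ccc1OCc1ccccc1 | intermediate
7 | 1-[4-(benzyloxy)-3-methoxyphenyl]hept-6-en-3-one | C=CCCC(=O)CCc1ccc(OCc2ccccc2)c(OC)c1 | intermediate
8 | (E)-1,7-bis[4-(benzyloxy)-3-methoxyphenyl]hept-6-en-3-one | COc1cc(/C=C/CCC(=O)CCc2ccc(OCc3ccccc3)c(OC)c2)ccc1OCc1ccccc1 | intermediate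
9 | 1,7-bis[4-(benzyloxy)-3-methoxyphenyl]heptan-3-one | COc1cc(CCCCC(=O)CCc2ccc(OCc3ccccc3)c(OC)c2)ccc1OCc1ccccc1 | intermediate
10 | 1,7-bis(4-hydroxy-3-methoxyphenyl)heptan-3-one | COc1cc(CCCCC(=O)CCc2ccc(O)c(OC)c2)ccc1O | target

**Step count**
Total: 4 steps. Longest linear sequence: 3 steps (step 1 or step 2, then steps 3 and 4).

**Steps most likely to fail**

Step 3. Running both arylations on one dienol in one pot is the untested part of the route. Several things may go wrong:
- arylation at the internal carbon of the unactivated C6=C7 alkene, which gives a branched chain that hydrogenation cannot correct;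
- β-hydride elimination away from the carbinol, so that the C3 hydroxyl is kept;
- 5-exo carbopalladation of the second alkene by the alkylpalladium intermediate;
- stalling after the first arylation as palladium black separates.

The fallback sets out from 6 and builds the chain by an aldol reaction. Jeffery-type Heck arylation of but-3-en-2-ol with 6 (Pd(OAc)2, n-Bu4NCl, NaHCO3, DMF) should give 4-[4-(benzyloxy)-3-methoxyphenyl]butan-2-one F1. The same reaction of 6 with prop-2-en-1-ol should give 3-[4-(benzyloxy)-3-methoxyphenyl]propanal F2. Kinetic deprotonation of F1 at its methyl group (LDA, THF, −78 °C) and addition of F2 should give racemic 1,7-bis[4-(benzyloxy)-3-methoxyphenyl]-5-hydroxyheptan-3-one F3. Dehydration (cat. TsOH, toluene, 80 °C) should then give (E)-1,7-bis[4-(benzyloxy)-3-methoxyphenyl]hept-4-en-3-one F4. F4 is an alkene-position isomer of 8. Under the conditions of step 4 it should be reduced in the flask to 9, where the fallback rejoins the route, and then on to 10.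

Step 4. Halide or ammonium residues from step 3 may poison the catalyst so that hydrogenolysis stalls at partly debenzylated material, or forcing conditions may reduce the C3 ketone. The fallback sets out from 8 and separates the two operations. The alkene is saturated with the benzyl ethers kept (H2, Pd/C poisoned with Ph2S, EtOAc, rt), and 9 is now isolated. Both aryl benzyl ethers are then cleaved without a reductant (BCl3, pentamethylbenzene, CH2Cl2, −78 °C), which returns to the route at 10. This fallback makes no compound outside the list (F0).

Step 1. Acrolein may undergo conjugate addition or oligomerise under the basic Grignard conditions, and the volatile dienol may be lost on isolation. The fallback sets out from 2 and reverses the roles of the partners. Formylation of 2 with N,N-dimethylformamide (THF, 0 °C; aq. HCl work-up) should give pent-4-enal F5. Addition of vinylmagnesium bromide (THF, −78 → 0 °C) then gives the same alkoxide 3, where the fallback rejoins the route, and the usual work-up gives 4.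

**Further compounds**
F1 | step 3 | 4-[4-(benzyloxy)-3-methoxyphenyl]butan-2-one | CC(=O)CCc1ccc(OCc2ccccc2)c(OC)c1
F2 | step 3 | 3-[4-(benzyloxy)-3-methoxyphenyl]propanal | O=CCCc1ccc(OCc2ccccc2)c(OC)c1
F3 | step 3 | 1,7-bis[4-(benzyloxy)-3-methoxyphenyl]-5-hydroxyheptan-3-one (racemic) | COc1cc(CCC(O)CC(=O)CCc2ccc(OCc3ccccc3)c(OC)c2)ccc1OCc1ccccc1
F4 | step 3 | (E)-1,7-bis[4-(benzyloxy)-3-methoxyphenyl]hept-4-en-3-one | COc1cc(CC/C=C/C(=O)CCc2ccc(OCc3ccccc3)c(OC)c2)ccc1OCc1ccccc1
F0 | step 4 | none | none
F5 | step 1 | pent-4-enal | C=CCCC=O
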